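**Retrosynthetic overview**
1. No ring is formed at any stage: the only ring, the para-substituted benzene ring, is bought intact in tyrosol 1.
2. C–O disconnection (formed first): the primary-alcohol ester of 1 with 3-bromopropanoic acid 2 gives β-bromo ester 3, the precursor of an ester homoenolate.
3. Key C–C disconnection (formed last): C3–C4 of the pentacosanoyl chain. The β-carbon of 3, by nature an acceptor carbon, is turned into a nucleophile (zinc homoenolate) and joined to the electrophilic C1 of 1-bromodocosane 4 (C3 + C22 = C25), passing through in-flask species 5, 6 and 7 to target 8.
4. The phenol is masked only inside that pot (trimethylsilyl ether, lost in the acidic work-up), so there is no separate protection or deprotection step.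

Assumption: the target has no stereocentre or other stereogenic element, so the "single enantiomer" is simply the one achiral structure and nothing has to be set.

Abbreviations: BSA = N,O-bis(trimethylsilyl)acetamide; DMI = 1,3-dimethylimidazolidin-2-one; IPr = 1,3-bis(2,6-diisopropylphenyl)imidazol-2-ylidene; TsOH = 4-toluenesulfonic acid.

**Route**

Step 1
Reactants: 1 tyrosol, 2-(4-hydroxyphenyl)ethanol (1.0 equiv); 2 3-bromopropanoic acid (1.2 equiv)
Product: 3 2-(4-hydroxyphenyl)ethyl 3-bromopropanoate
Conditions: TsOH·H2O (5 mol %), toluene, reflux, Dean–Stark trap, 5 h
Reagents that add atoms: none
Why: Fischer esterification with azeotropic removal of water acylates only the aliphatic hydroxyl, because the phenol is too poor a nucleophile under acid-catalysed equilibrium conditions and the primary C–Br bond is inert to hot TsOH; no stereocentre is involved.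

Step 2
Reactants: 3 2-(4-hydroxyphenyl)ethyl 3-bromopropanoate (1.5 equiv); 4 1-bromodocosane (1.0 equiv)
Product: 8 2-(4-hydroxyphenyl)ethyl pentacosanoate, via aryl trimethylsilyl ether 5 (not isolated), via zinc homoenolate 6 (not isolated), via silylated pentacosanoate 7 (not isolated)
Conditions: BSA (1.1 equiv to 3), THF, 25 °C, then evaporate; Zn dust (2 equiv), I2 (5 mol %), DMI, 70 °C; then 4, PdCl2(IPr)(3-chloropyridine) (2 mol %), LiBr (2 equiv), THF/DMI 2:1, 25 to 45 °C; then 1 M HCl, THF, 25 °C
Reagents that add atoms: none
Why: Zinc insertion into the β-bromo ester gives a chelate-stabilised ester homoenolate whose nucleophilic β-carbon is joined to the electrophilic primary bromide by an alkyl–alkyl Negishi coupling; the bulky carbene ligand on palladium (divalent precatalyst, reduced in the flask to zerovalent palladium) suppresses β-hydride elimination, the transient silyl ether keeps the acidic phenol away from the C–Zn bond and is hydrolysed in the work-up, and no stereocentre is created.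

Practical notes for step 2:
- Evaporating after silylation removes excess BSA and its by-product before zinc is added.
- Zinc insertion must be complete before 4 and the catalyst are added, so that no unreacted 5 competes as an electrophile.
- Yield is counted on 4. The expected by-products (2-(4-hydroxyphenyl)ethyl propanoate from excess 6, docosane, tetratetracontane) differ widely in polarity from 8 and are removed on silica, followed by recrystallisation.

**Compound list**
1 | tyrosol, 2-(4-hydroxyphenyl)ethanol | OCCc1ccc(O)cc1 | starting material
2 | 3-bromopropanoic acid | OC(=O)CCBr | starting material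
3 | 2-(4-hydroxyphenyl)ethyl 3-bromopropanoate | BrCCC(=O)OCCc1ccc(O)cc1 | intermediate
4 | 1-bromodocosane | CCCCCCCCCCCCCCCCCCCCCCBr | starting material
5 | 2-[4-(trimethylsilyloxy)phenyl]ethyl 3-bromopropanoate | BrCCC(=O)OCCc1ccc(O[Si](C)(C)C)cc1 | intermediate
6 | bromo{3-oxo-3-[2-(4-trimethylsilyloxyphenyl)ethoxy]propyl}zinc | Br[Zn]CCC(=O)OCCc1ccc(O[Si](C)(C)C)cc1 | intermediate
7 | 2-[4-(trimethylsilyloxy)phenyl]ethyl pentacosanoate | CCCCCCCCCCCCCCCCCCCCCCCCC(=O)OCCc1ccc(O[Si](C)(C)C)cc1 | intermediate
8 | 2-(4-hydroxyphenyl)ethyl pentacosanoate | CCCCCCCCCCCCCCCCCCCCCCCCC(=O)OCCc1ccc(O)cc1 | target

**Step count and risks**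
Total step count: 2. Longest linear sequence: 2 (1 → 3 → 8).

The route has only two steps, so the three entries below are its three separate operations that can fail: the two stages of step 2, then step 1.

Risk 1, step 2, coupling stage. The ester-chelated homoenolate 6 may transmetalate slowly, and the alkylpalladium species may undergo β-hydride elimination or homocoupling, giving docosane, docosene and little 8. The fallback gives up the organometallic coupling for a radical conjugate addition. It sets out from 1: Fischer esterification with acrylic acid (TsOH·H2O, 4-methoxyphenol as inhibitor, toluene, Dean–Stark trap) gives 2-(4-hydroxyphenyl)ethyl prop-2-enoate F1. The docosyl radical, generated from 4 with tris(trimethylsilyl)silane and azobisisobutyronitrile in toluene at 80 °C, adds to the β-carbon of F1 (Giese addition), and hydrogen transfer from the silane gives the target. The free phenol is tolerated, and the fallback comes back to the route at 8.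

Risk 2, step 2, silylation and zinc-insertion stage. If the aryl silyl ether is lost early, the phenol protonates the C–Zn bond and only the propanoate of tyrosol is obtained. The fallback keeps the phenol away from all organometallic chemistry by forming the ester C–O bond last. It sets out from 4: coupling with commercially available (3-ethoxy-3-oxopropyl)zinc bromide under the same PdCl2(IPr)(3-chloropyridine)/LiBr conditions gives ethyl pentacosanoate F2. Transesterification of F2 with 1, catalysed by immobilised Candida antarctica lipase B in 2-methylbutan-2-ol at 70 °C under reduced pressure, acylates only the aliphatic hydroxyl, and the fallback comes back to the route at 8.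

Risk 3, step 1. Hot acid may cause some loss of HBr (acrylate formation) or traces of phenolic ester. The fallback replaces the acid-catalysed equilibrium by an irreversible enzymatic acyl transfer at 40 °C. It sets out from 2: transvinylation with vinyl acetate (Pd(OAc)2 and KOH, both catalytic, 25 °C) gives ethenyl 3-bromopropanoate F3. Immobilised Candida antarctica lipase B then transfers the acyl group of F3 to the aliphatic hydroxyl of 1 only (tert-butyl methyl ether, 40 °C), and the fallback comes back to the route at 3.

**Further compounds**
F1 | step 2 | 2-(4-hydroxyphenyl)ethyl prop-2-enoate | C=CC(=O)OCCc1ccc(O)cc1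
F2 | step 2 | ethyl pentacosanoate | CCCCCCCCCCCCCCCCCCCCCCCCC(=O)OCC
F3 | step 1 | ethenyl 3-bromopropanoate | C=COC(=O)CCBr
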